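**Retrosynthetic overview**

1. The target is a resveratrol trimer: a 2,3-trans-diaryl-1-alkylidene-indane (benzo ring = ring A, carrying the 4,6-diol) joined through the exocyclic CH to C5 of a trans-2,3-diaryl-2,3-dihydrobenzofuran (DHB).
2. Key disconnection: both bonds from ring A to the cyclopentane (C7a–C1 and C3a–C3) are cut at once. Ring A is brought in as 3,5-bis(benzyloxy)phenylboronic acid used as a 1,2-dimetalloarene equivalent; the three-carbon partner is an alkyne-tethered para-quinone methide.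
3. Enabling feature: ring A is a symmetric 3,5-dioxygenated aryl, so C7a (meta to both oxygens) can carry boron and the two neighbouring ortho C–H bonds (future C3a) are equivalent; the exocyclic C1=CH carries its H cis to ring A (the H a 1,4-shift delivers); C3 is para-hydroxybenzylic, i.e. the exocyclic carbon of a latent quinone methide.
4. The precursor comes from a Sonogashira union of an enantiopure 5-iodo-DHB (rhodium-carbene C–H insertion, then C2 epimerization) with an (S)-propargylic arene (nickel-catalysed enantioconvergent Negishi arylation), followed by Ag2O oxidation of the hindered phenol.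
5. Ring order: DHB furan ring (step 5), then the indane five-membered ring (step 14), then removal of benzyl and tert-butyl groups.

Key step: step 14

Assumption: the sense of induction of Rh2(R-PTAD)4 in step 5 is taken by analogy with related substrates; if a first run shows the opposite sense, the antipodal ligand is used and nothing else changes. In step 11, whichever enantiomer of the indanyl-pybox nickel catalyst delivers (S)-20 is taken, as judged from a first run.

Notation: Bn = benzyl, TMS = trimethylsilyl, "DHB-5-yl" = (2R,3R)-2-[4-(benzyloxy)phenyl]-3-[3,5-bis(benzyloxy)phenyl]-2,3-dihydro-1-benzofuran-5-yl.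

**Route**

Step 1
Reactants: 1 2-hydroxy-5-iodobenzaldehyde; 2 1-(benzyloxy)-4-(chloromethyl)benzene
Product: 3 2-{[4-(benzyloxy)phenyl]methoxy}-5-iodobenzaldehyde
Conditions: K2CO3, KI (cat.), DMF, 60 °C
Reagents that add atoms: none
Why: Williamson ether synthesis; the phenoxide of 1 is alkylated by the benzylic chloride, installing the benzylic CH2 that later becomes C2 of the dihydrobenzofuran.

Step 2
Reactants: 3 2-{[4-(benzyloxy)phenyl]methoxy}-5-iodobenzaldehyde; 4 1,3-bis(benzyloxy)-5-bromobenzene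
Product: 6 [3,5-bis(benzyloxy)phenyl](2-{[4-(benzyloxy)phenyl]methoxy}-5-iodophenyl)methanol (racemic), via arylmagnesium bromide 5 (not isolated)
Conditions: Mg, THF, reflux; then 3, THF, −40 to 0 °C; H2O
Reagents that add atoms: none
Why: Grignard addition to the aldehyde should outrun halogen–metal exchange at the aryl iodide at low temperature; the carbinol centre stays racemic because it is oxidized next.

Step 3
Reactants: 6 the diaryl carbinol
Product: 7 [3,5-bis(benzyloxy)phenyl](2-{[4-(benzyloxy)phenyl]methoxy}-5-iodophenyl)methanone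
Conditions: MnO2, CH2Cl2, rt
Reagents that add atoms: none
Why: MnO2 oxidation of a doubly benzylic alcohol should give the benzophenone without touching benzyl ethers or the iodide.

Step 4
Reactants: 7 the benzophenone
Product: 8 hydrazone of 7 (E/Z mixture)
Conditions: N2H4·H2O, AcOH (cat.), EtOH, reflux
Reagents that add atoms: hydrazine, NN
Why: Hydrazone condensation of the diaryl ketone provides the precursor of a donor/donor diazo compound.

Step 5
Reactants: 8 the hydrazone
Product: 10 (2S,3R)-2-[4-(benzyloxy)phenyl]-3-[3,5-bis(benzyloxy)phenyl]-5-iodo-2,3-dihydro-1-benzofuran (cis), via diaryldiazomethane 9 (not isolated)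
Conditions: MnO2, CH2Cl2, 0 °C, filter; then Rh2(R-PTAD)4 (1 mol%), CH2Cl2/MeCN, −20 °C
Reagents that add atoms: none
Why: MnO2 dehydrogenates the hydrazone to the diazo compound, and the chiral dirhodium carboxylate converts it into a donor/donor carbene that undergoes enantioselective intramolecular C–H insertion into the ether benzylic C–H; the catalyst sets C3 as R and the compact insertion transition state places the two aryl groups cis.

Step 6
Reactants: 10 the cis-dihydrobenzofuran
Product: 11 (2R,3R)-2-[4-(benzyloxy)phenyl]-3-[3,5-bis(benzyloxy)phenyl]-5-iodo-2,3-dihydro-1-benzofuran (trans)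
Conditions: TFA (20 mol%), CH2Cl2, 0 °C to rt
Reagents that add atoms: none
Why: Acid-mediated epimerization; reversible ionization of the C2–O bond to a para-alkoxybenzyl cation and reclosure should equilibrate C2 to the more stable 2,3-trans isomer while C3 is untouched.

Step 7
Reactants: 12 (3,5-di-tert-butyl-4-hydroxyphenyl)acetic acid
Product: 13 2-(3,5-di-tert-butyl-4-hydroxyphenyl)-N-methoxy-N-methylacetamide
Conditions: CDI, CH2Cl2, rt; then MeNHOMe·HCl, rt
Reagents that add atoms: N,O-dimethylhydroxylamine hydrochloride, CNOC.Cl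
Why: Amide coupling through the acyl imidazolide gives the Weinreb amide; the hindered phenol should not acylate.

Step 8
Reactants: 13 the Weinreb amide; 14 lithium (trimethylsilyl)acetylide (commercial THF solution)
Product: 15 1-{3,5-di-tert-butyl-4-[(trimethylsilyl)oxy]phenyl}-4-(trimethylsilyl)but-3-yn-2-one
Conditions: 14 (2.2 equiv), THF, −78 to 0 °C; TMSCl, 0 °C to rt; aq. NaHCO3
Reagents that add atoms: chlorotrimethylsilane, C[Si](C)(C)Cl
Why: Weinreb ketone synthesis; one equivalent of acetylide deprotonates the phenol, the second adds once to the amide (stable chelate), and the hindered lithium phenoxide is silylated in the same flask so the phenol is masked for the next three steps.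

Step 9
Reactants: 15 the ynone
Product: 16 1-{3,5-di-tert-butyl-4-[(trimethylsilyl)oxy]phenyl}-4-(trimethylsilyl)but-3-yn-2-ol (racemic)
Conditions: NaBH4, EtOH/THF, −20 °C
Reagents that add atoms: none
Why: Borohydride 1,2-reduction of the ynone gives the racemic propargylic alcohol, whose configuration is irrelevant for the stereoconvergent coupling that follows.

Step 10
Reactants: 16 the propargylic alcohol
Product: 17 [3-bromo-4-{3,5-di-tert-butyl-4-[(trimethylsilyl)oxy]phenyl}but-1-yn-1-yl]trimethylsilane (racemic)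
Conditions: CBr4, PPh3, CH2Cl2, 0 °C
Reagents that add atoms: tetrabromomethane, BrC(Br)(Br)Br
Why: The Appel reaction converts the propargylic alcohol into the secondary propargylic bromide under neutral conditions.

Step 11
Reactants: 17 the racemic propargylic bromide; 18 [3,5-bis(benzyloxy)phenyl]boronic acid
Product: 20 [(3S)-3-[3,5-bis(benzyloxy)phenyl]-4-{3,5-di-tert-butyl-4-[(trimethylsilyl)oxy]phenyl}but-1-yn-1-yl]trimethylsilane, via arylethylzinc reagent 19 (not isolated)
Conditions: 18, Et2Zn, toluene, 60 °C, then volatiles off; NiCl2(dme) (5 mol%), indanyl-pybox (6.5 mol%) of the required handedness, DME, −20 °C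
Reagents that add atoms: none
Why: Nickel-catalysed enantioconvergent Negishi arylation of a racemic propargylic bromide; both enantiomers pass through one propargylic radical and the chiral pybox–nickel catalyst sets the new centre as S, the silyl cap directing coupling to the propargylic rather than the allenyl position.

Step 12
Reactants: 20 the (S)-silylalkyne; 11 the trans-iodo-dihydrobenzofuran
Product: 21 4-{(2S)-2-[3,5-bis(benzyloxy)phenyl]-4-(DHB-5-yl)but-3-yn-1-yl}-2,6-di-tert-butylphenol
Conditions: Pd(PPh3)2Cl2 (5 mol%), CuI (10 mol%), TBAF (2.5 equiv), THF, 0 °C to rt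
Reagents that add atoms: none
Why: Sonogashira coupling with in situ fluoride desilylation should join the two fragments at the aryl iodide under mild conditions, and the same fluoride frees the phenol.

Step 13
Reactants: 21 the phenol–alkyne
Product: 22 4-{(2S)-2-[3,5-bis(benzyloxy)phenyl]-4-(DHB-5-yl)but-3-yn-1-ylidene}-2,6-di-tert-butylcyclohexa-2,5-dien-1-one
Conditions: Ag2O, CH2Cl2, rt, dark
Reagents that add atoms: none
Why: Two-electron oxidation of a 4-alkyl-2,6-di-tert-butylphenol by Ag2O should give the persistent para-quinone methide, the tert-butyl groups blocking dimerization; the neutral medium should leave the acidic C2–H untouched.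

Step 14
Reactants: 22 the alkyne-tethered quinone methide; 18 [3,5-bis(benzyloxy)phenyl]boronic acid
Product: 23 (1E,2S,3S)-4,6-bis(benzyloxy)-2-[3,5-bis(benzyloxy)phenyl]-1-[(DHB-5-yl)methylidene]-3-(3,5-di-tert-butyl-4-hydroxyphenyl)-2,3-dihydro-1H-indene
Conditions: [Rh(OH)(cod)]2 (2.5 mol%), 18 (2 equiv), 1,4-dioxane/H2O (20:1), 40 °C
Reagents that add atoms: none
Why: Proposed new method: the arylrhodium formed from 18 by transmetalation should add syn across the alkyne of 22 with the aryl going to the carbon that bears the sp3 branch (rhodium prefers the aryl-substituted carbon); the alkenylrhodium cannot reach the quinone methide (a four-membered closure) and should instead undergo alkenyl-to-aryl 1,4-rhodium shift to an ortho carbon of the new ring A, and this arylrhodium then adds 1,6 to the exocyclic quinone methide carbon, with rearomatization to the hindered phenoxide and protonolysis regenerating Rh–OH. The closest known reaction types are the rhodium-catalysed annulation of arylboron reagents (as 1,2-dimetalloarene equivalents) with alkyne-tethered enones to 1-alkylidene-indanes by the same carborhodation/1,4-shift/conjugate-addition sequence, and the rhodium-catalysed 1,6-addition of arylboronic acids to 2,6-di-tert-butyl quinone methides; the new element is the quinone methide as terminating acceptor. The only ring closed is the five-membered carbocycle, by 5-exo-trig attack forming C3a–C3, the C7a–C1 bond having been made in the intermolecular carborhodation. The new C3 centre is controlled by the existing C2 centre (the quinone methide ring is expected to add anti to the C2 aryl group in the envelope transition state, giving the 2,3-trans indane), and the E alkene follows from syn-carborhodation and retentive replacement of rhodium by the migrating ortho hydrogen. The step needs carborhodation with aryl at C1, alkyne insertion faster than direct 1,6-arylation of the quinone methide, and a single site for the 1,4-shift; these are secured by the aryl/alkyl bias of the alkyne, by the higher reactivity of alkynes toward arylrhodium together with shielding of the quinone methide carbon by the branched C2 substituent, and by the symmetry of the 3,5-bis(benzyloxy)phenyl group, whose two ortho C–H bonds are equivalent.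

Step 15
Reactants: 23 the protected indane
Product: 24 (1E,2S,3S)-3-(3,5-di-tert-butyl-4-hydroxyphenyl)-1-{[(2R,3R)-3-(3,5-dihydroxyphenyl)-2-(4-hydroxyphenyl)-2,3-dihydro-1-benzofuran-5-yl]methylidene}-2-(3,5-dihydroxyphenyl)-2,3-dihydro-1H-indene-4,6-diol
Conditions: BCl3, pentamethylbenzene, CH2Cl2, −78 °C; MeOH
Reagents that add atoms: none
Why: Lewis-acid debenzylation with BCl3 and pentamethylbenzene as a non-basic cation scavenger should cleave the seven aryl benzyl ethers at low temperature without reducing the alkene or opening the dihydrobenzofuran.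

Step 16
Reactants: 24 the di-tert-butyl octaphenol
Product: 25 (1E,2S,3S)-1-{[(2R,3R)-3-(3,5-dihydroxyphenyl)-2-(4-hydroxyphenyl)-2,3-dihydro-1-benzofuran-5-yl]methylidene}-2-(3,5-dihydroxyphenyl)-3-(4-hydroxyphenyl)-2,3-dihydro-1H-indene-4,6-diol (CNP0184753.1)
Conditions: AlCl3, toluene/MeNO2, 50 °C
Reagents that add atoms: none
Why: Retro-Friedel–Crafts de-tert-butylation; AlCl3 should transfer the two tert-butyl groups from the phenol ring to toluene, leaving the target.

**Compound list**

1 | 2-hydroxy-5-iodobenzaldehyde | O=Cc1cc(I)ccc1O | starting material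
2 | 1-(benzyloxy)-4-(chloromethyl)benzene | ClCc1ccc(OCc2ccccc2)cc1 | starting material
3 | 2-{[4-(benzyloxy)phenyl]methoxy}-5-iodobenzaldehyde | O=Cc1cc(I)ccc1OCc1ccc(OCc2ccccc2)cc1 | intermediate
4 | 1,3-bis(benzyloxy)-5-bromobenzene | Brc1cc(OCc2ccccc2)cc(OCc2ccccc2)c1 | starting material
5 | [3,5-bis(benzyloxy)phenyl]magnesium bromide | Br[Mg]c1cc(OCc2ccccc2)cc(OCc2ccccc2)c1 | intermediate (not isolated)
6 | [3,5-bis(benzyloxy)phenyl](2-{[4-(benzyloxy)phenyl]methoxy}-5-iodophenyl)methanol, racemic | OC(c1cc(OCc2ccccc2)cc(OCc2ccccc2)c1)c1cc(I)ccc1OCc1ccc(OCc2ccccc2)cc1 | intermediate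
7 | [3,5-bis(benzyloxy)phenyl](2-{[4-(benzyloxy)phenyl]methoxy}-5-iodophenyl)methanone | O=C(c1cc(OCc2ccccc2)cc(OCc2ccccc2)c1)c1cc(I)ccc1OCc1ccc(OCc2ccccc2)cc1 | intermediate
8 | hydrazone of 7 | NN=C(c1cc(OCc2ccccc2)cc(OCc2ccccc2)c1)c1cc(I)ccc1OCc1ccc(OCc2ccccc2)cc1 | intermediate
9 | 2-{[3,5-bis(benzyloxy)phenyl](diazo)methyl}-1-{[4-(benzyloxy)phenyl]methoxy}-4-iodobenzene | [N-]=[N+]=C(c1cc(OCc2ccccc2)cc(OCc2ccccc2)c1)c1cc(I)ccc1OCc1ccc(OCc2ccccc2)cc1 | intermediate (not isolated)
10 | (2S,3R)-2-[4-(benzyloxy)phenyl]-3-[3,5-bis(benzyloxy)phenyl]-5-iodo-2,3-dihydro-1-benzofuran (cis) | Ic1ccc2c(c1)[C@@H](c1cc(OCc3ccccc3)cc(OCc3ccccc3)c1)[C@@H](c1ccc(OCc3ccccc3)cc1)O2 | intermediate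
11 | (2R,3R)-2-[4-(benzyloxy)phenyl]-3-[3,5-bis(benzyloxy)phenyl]-5-iodo-2,3-dihydro-1-benzofuran (trans) | Ic1ccc2c(c1)[C@@H](c1cc(OCc3ccccc3)cc(OCc3ccccc3)c1)[C@H](c1ccc(OCc3ccccc3)cc1)O2 | intermediate
12 | (3,5-di-tert-butyl-4-hydroxyphenyl)acetic acid | OC(=O)Cc1cc(C(C)(C)C)c(O)c(C(C)(C)C)c1 | starting material
13 | 2-(3,5-di-tert-butyl-4-hydroxyphenyl)-N-methoxy-N-methylacetamide | CON(C)C(=O)Cc1cc(C(C)(C)C)c(O)c(C(C)(C)C)c1 | intermediate
14 | lithium (trimethylsilyl)acetylide | [Li]C#C[Si](C)(C)C | starting material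
15 | 1-{3,5-di-tert-butyl-4-[(trimethylsilyl)oxy]phenyl}-4-(trimethylsilyl)but-3-yn-2-one | C[Si](C)(C)C#CC(=O)Cc1cc(C(C)(C)C)c(O[Si](C)(C)C)c(C(C)(C)C)c1 | intermediate
16 | 1-{3,5-di-tert-butyl-4-[(trimethylsilyl)oxy]phenyl}-4-(trimethylsilyl)but-3-yn-2-ol, racemic | C[Si](C)(C)C#CC(O)Cc1cc(C(C)(C)C)c(O[Si](C)(C)C)c(C(C)(C)C)c1 | intermediate
17 | [3-bromo-4-{3,5-di-tert-butyl-4-[(trimethylsilyl)oxy]phenyl}but-1-yn-1-yl]trimethylsilane, racemic | C[Si](C)(C)C#CC(Br)Cc1cc(C(C)(C)C)c(O[Si](C)(C)C)c(C(C)(C)C)c1 | intermediate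
18 | [3,5-bis(benzyloxy)phenyl]boronic acid | OB(O)c1cc(OCc2ccccc2)cc(OCc2ccccc2)c1 | starting material
19 | [3,5-bis(benzyloxy)phenyl](ethyl)zinc | CC[Zn]c1cc(OCc2ccccc2)cc(OCc2ccccc2)c1 | intermediate (not isolated)
20 | [(3S)-3-[3,5-bis(benzyloxy)phenyl]-4-{3,5-di-tert-butyl-4-[(trimethylsilyl)oxy]phenyl}but-1-yn-1-yl]trimethylsilane | C[Si](C)(C)C#C[C@@H](Cc1cc(C(C)(C)C)c(O[Si](C)(C)C)c(C(C)(C)C)c1)c1cc(OCc2ccccc2)cc(OCc2ccccc2)c1 | intermediate
21 | 4-{(2S)-2-[3,5-bis(benzyloxy)phenyl]-4-(DHB-5-yl)but-3-yn-1-yl}-2,6-di-tert-butylphenol | c1(C#C[C@@H](Cc2cc(C(C)(C)C)c(O)c(C(C)(C)C)c2)c2cc(OCc3ccccc3)cc(OCc3ccccc3)c2)ccc2c(c1)[C@@H](c1cc(OCc3ccccc3)cc(OCc3ccccc3)c1)[C@H](c1ccc(OCc3ccccc3)cc1)O2 | intermediate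
22 | 4-{(2S)-2-[3,5-bis(benzyloxy)phenyl]-4-(DHB-5-yl)but-3-yn-1-ylidene}-2,6-di-tert-butylcyclohexa-2,5-dien-1-one | c1(C#C[C@@H](C=C2C=C(C(C)(C)C)C(=O)C(C(C)(C)C)=C2)c2cc(OCc3ccccc3)cc(OCc3ccccc3)c2)ccc2c(c1)[C@@H](c1cc(OCc3ccccc3)cc(OCc3ccccc3)c1)[C@H](c1ccc(OCc3ccccc3)cc1)O2 | intermediate
23 | (1E,2S,3S)-4,6-bis(benzyloxy)-2-[3,5-bis(benzyloxy)phenyl]-1-[(DHB-5-yl)methylidene]-3-(3,5-di-tert-butyl-4-hydroxyphenyl)-2,3-dihydro-1H-indene | Oc1c(C(C)(C)C)cc([C@H]2c3c(OCc5ccccc5)cc(OCc5ccccc5)cc3/C(=C/c3ccc4c(c3)[C@@H](c3cc(OCc5ccccc5)cc(OCc5ccccc5)c3)[C@H](c3ccc(OCc5ccccc5)cc3)O4)[C@@H]2c2cc(OCc5ccccc5)cc(OCc5ccccc5)c2)cc1C(C)(C)C | intermediate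
24 | (1E,2S,3S)-3-(3,5-di-tert-butyl-4-hydroxyphenyl)-1-{[(2R,3R)-3-(3,5-dihydroxyphenyl)-2-(4-hydroxyphenyl)-2,3-dihydro-1-benzofuran-5-yl]methylidene}-2-(3,5-dihydroxyphenyl)-2,3-dihydro-1H-indene-4,6-diol | Oc1c(C(C)(C)C)cc([C@H]2c3c(O)cc(O)cc3/C(=C/c3ccc4c(c3)[C@@H](c3cc(O)cc(O)c3)[C@H](c3ccc(O)cc3)O4)[C@@H]2c2cc(O)cc(O)c2)cc1C(C)(C)C | intermediate
25 | (1E,2S,3S)-1-{[(2R,3R)-3-(3,5-dihydroxyphenyl)-2-(4-hydroxyphenyl)-2,3-dihydro-1-benzofuran-5-yl]methylidene}-2-(3,5-dihydroxyphenyl)-3-(4-hydroxyphenyl)-2,3-dihydro-1H-indene-4,6-diol | Oc1ccc([C@H]2c3c(O)cc(O)cc3/C(=C/c3ccc4c(c3)[C@@H](c3cc(O)cc(O)c3)[C@H](c3ccc(O)cc3)O4)[C@@H]2c2cc(O)cc(O)c2)cc1 | target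

**Count and risks**

Total steps: 16. Longest linear sequence: 11 steps (steps 1–6, then 12–16).

Steps most likely to fail:

Step 14 (carries the label). What may go wrong: protonation of the alkenylrhodium before the 1,4-shift, carborhodation with the opposite regiochemistry (leading to a six-membered closure), direct 1,6-arylation of the quinone methide, or tautomerization of the quinone methide with loss of the C2 centre. The fallback uses known reactions only, sets out from 21 and comes back at 23. Rhodium-catalysed syn-hydroarylation of the alkyne of 21 with 18 ([Rh(OH)(cod)]2, dioxane/H2O, 60 °C) should give 4-{(2S,3E)-2,3-bis[3,5-bis(benzyloxy)phenyl]-4-(DHB-5-yl)but-3-en-1-yl}-2,6-di-tert-butylphenol F1, in which ring A already sits on C1 and C2 is no longer propargylic. Ag2O oxidation should then give the corresponding quinone methide F2. BF3·OEt2 in CH2Cl2 at −78 °C should close the indane by intramolecular Friedel–Crafts alkylation of the activated ring A position (ortho and para to the benzyloxy groups) by the quinone methide, trans to the C2 aryl group, giving 23.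

Step 11. What may go wrong: low enantioselectivity with this β-aryl-substituted propargylic bromide, or loss of the bromide by elimination to the enyne or by reduction of the propargylic radical. The fallback sets out from 17 and comes back at 21. Coupling of 17 with 19 under an achiral nickel catalyst (NiCl2(dme), 2,2'-bipyridine) should give the racemic silylalkyne F3. The Sonogashira coupling of step 12 with enantiopure 11 then gives 21 together with its (2R) epimer F4, and the two diastereomers are separated by preparative HPLC. The stereocentre is thus obtained by separation of diastereomers instead of asymmetric catalysis.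

Step 5. What may go wrong: insufficient enantio- or cis-selectivity of the carbene insertion with this heavily benzyloxylated substrate, or diversion of the diazo compound to the azine. The fallback sets out from 8 and comes back at 11. Oxidation of 8 as before and cyclization with achiral Rh2(OAc)4 should give the racemic cis-2-[4-(benzyloxy)phenyl]-3-[3,5-bis(benzyloxy)phenyl]-5-iodo-2,3-dihydro-1-benzofuran F5. TFA epimerization gives the racemic trans isomer F6, which is resolved by preparative HPLC on a chiral stationary phase to give 11.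

Further compounds
F1 | step 14 | 4-{(2S,3E)-2,3-bis[3,5-bis(benzyloxy)phenyl]-4-(DHB-5-yl)but-3-en-1-yl}-2,6-di-tert-butylphenol | c1(/C=C(/c2cc(OCc3ccccc3)cc(OCc3ccccc3)c2)[C@@H](Cc2cc(C(C)(C)C)c(O)c(C(C)(C)C)c2)c2cc(OCc3ccccc3)cc(OCc3ccccc3)c2)ccc2c(c1)[C@@H](c1cc(OCc3ccccc3)cc(OCc3ccccc3)c1)[C@H](c1ccc(OCc3ccccc3)cc1)O2
F2 | step 14 | 4-{(2S,3E)-2,3-bis[3,5-bis(benzyloxy)phenyl]-4-(DHB-5-yl)but-3-en-1-ylidene}-2,6-di-tert-butylcyclohexa-2,5-dien-1-one | c1(/C=C(/c2cc(OCc3ccccc3)cc(OCc3ccccc3)c2)[C@@H](C=C2C=C(C(C)(C)C)C(=O)C(C(C)(C)C)=C2)c2cc(OCc3ccccc3)cc(OCc3ccccc3)c2)ccc2c(c1)[C@@H](c1cc(OCc3ccccc3)cc(OCc3ccccc3)c1)[C@H](c1ccc(OCc3ccccc3)cc1)O2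
F3 | step 11 | [3-[3,5-bis(benzyloxy)phenyl]-4-{3,5-di-tert-butyl-4-[(trimethylsilyl)oxy]phenyl}but-1-yn-1-yl]trimethylsilane, racemic | C[Si](C)(C)C#CC(Cc1cc(C(C)(C)C)c(O[Si](C)(C)C)c(C(C)(C)C)c1)c1cc(OCc2ccccc2)cc(OCc2ccccc2)c1
F4 | step 11 | 4-{(2R)-2-[3,5-bis(benzyloxy)phenyl]-4-(DHB-5-yl)but-3-yn-1-yl}-2,6-di-tert-butylphenol | c1(C#C[C@H](Cc2cc(C(C)(C)C)c(O)c(C(C)(C)C)c2)c2cc(OCc3ccccc3)cc(OCc3ccccc3)c2)ccc2c(c1)[C@@H](c1cc(OCc3ccccc3)cc(OCc3ccccc3)c1)[C@H](c1ccc(OCc3ccccc3)cc1)O2
F5 | step 5 | cis-2-[4-(benzyloxy)phenyl]-3-[3,5-bis(benzyloxy)phenyl]-5-iodo-2,3-dihydro-1-benzofuran, racemate (one enantiomer drawn) | Ic1ccc2c(c1)[C@@H](c1cc(OCc3ccccc3)cc(OCc3ccccc3)c1)[C@@H](c1ccc(OCc3ccccc3)cc1)O2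
F6 | step 5 | trans-2-[4-(benzyloxy)phenyl]-3-[3,5-bis(benzyloxy)phenyl]-5-iodo-2,3-dihydro-1-benzofuran, racemate (one enantiomer drawn) | Ic1ccc2c(c1)[C@@H](c1cc(OCc3ccccc3)cc(OCc3ccccc3)c1)[C@H](c1ccc(OCc3ccccc3)cc1)O2
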